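**Retrosynthetic overview**

1. The strategy rests on the oxygenated carbocycle C1'–C6'. Its two oxygen-bearing carbons, C2' (carbinol) and C5' (ketone), stand para, with the C11 methylene on C1' and the methyl on C4', so the ring is a masked hydroquinone whose two oxygens are differentiated.
2. Late stage: target ⇐ C5' dimethyl ketal with C2' alcohol ⇐ C1'–C6' epoxy enone ⇐ quinone monoketal ⇐ 2-alkyl-4-methoxy-5-methylphenol (C2' free OH, C5' OMe).
3. Key disconnection: the arene is split into a propargyl drimane (C1', C6'), pentacarbonyl[methoxy(isopropenyl)carbene]chromium (C5', C4', C3' and the methyl) and one CO ligand (C2').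
4. The propargyl drimane comes from (+)-sclareolide with rings A/B intact: C3 is hydroxylated to direct oxidation of the 4α-methyl and is then deoxygenated, the lactone carbonyl carbon becomes the internal alkyne carbon, and the C8 oxygen leaves to give the 7-ene.
5. Ring order: decalin from the chiral pool, then the six-membered carbocycle (step 11), then the oxirane (step 13).

Key step: step 11

Assumption: the name is read as the structure given by the SMILES; drimane numbering (C1–C10, C11 = CH2 on C9) is used for the decalin and primed numbers for the oxygenated ring; the C3-selective P450BM3 variant is taken to be available by expression in E. coli.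

**Route**

Step 1
Reactants: 1 (+)-sclareolide
Product: 2 3β-hydroxysclareolide
Conditions: C3-selective engineered P450BM3 variant (E. coli lysate), NADP+ (cat.), phosphite dehydrogenase, Na2HPO3, air, KPi buffer pH 8/DMSO, 25 °C
Reagents that add atoms: dioxygen, O=O
Why: Enzymatic C–H hydroxylation (P450 hydrogen abstraction/oxygen rebound) is known on sclareolide itself, where evolved BM3 variants should place the hydroxyl at C3 on the equatorial β face (set by the active site), whereas chemical oxidants prefer C2.

Step 2
Reactants: 2 3β-hydroxysclareolide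
Product: 5 3β-hydroxy-4α-(hydroxymethyl)sclareolide, via 3β-O-diethylhydrosilyl ether 3 (not isolated), via oxasilolane 4 (not isolated)
Conditions: Et2SiH2, [Ir(cod)OMe]2 (0.05 mol%), THF, rt; evaporate; [Ir(cod)OMe]2 (cat.), 3,4,7,8-Me4phen, norbornene, THF, 100–120 °C; then 30% H2O2, KHCO3, THF/MeOH, 50 °C
Reagents that add atoms: hydrogen peroxide, OO
Why: Hydroxyl-directed iridium-catalysed γ-C–H silylation followed by Tamao–Fleming oxidation, known on 3β-hydroxy-4,4-dimethyl terpenoids, should functionalise the equatorial 4α-methyl (the one the equatorial silyl ether reaches in a trans-fused oxasilolane), making C4 stereogenic with CH2OH α and CH3 β; the C–Si oxidation retains configuration.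

Step 3
Reactants: 5 3β-hydroxy-4α-(hydroxymethyl)sclareolide
Product: 6 4α-(tert-butyldimethylsilyloxymethyl)-3β-hydroxysclareolide
Conditions: TBSCl, imidazole, DMF, 0 °C → rt
Reagents that add atoms: tert-butyldimethylsilyl chloride, CC(C)(C)[Si](C)(C)Cl
Why: Silylation should select the primary alcohol over the secondary 3β-hydroxyl, which is flanked by the quaternary C4.

Step 4
Reactants: 6 4α-(tert-butyldimethylsilyloxymethyl)-3β-hydroxysclareolide
Product: 7 3β-O-(imidazol-1-ylthiocarbonyl) derivative of 6
Conditions: 1,1'-thiocarbonyldiimidazole, DMAP (cat.), 1,2-dichloroethane, 80 °C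
Reagents that add atoms: 1,1'-thiocarbonyldiimidazole, S=C(n1ccnc1)n1ccnc1
Why: Thioacylation of the only free hydroxyl prepares the radical deoxygenation and is compatible with the lactone and the silyl ether.

Step 5
Reactants: 7 3β-O-(imidazol-1-ylthiocarbonyl) derivative of 6
Product: 8 4α-(tert-butyldimethylsilyloxymethyl)sclareolide
Conditions: Bu3SnH, AIBN (cat.), toluene, 110 °C
Reagents that add atoms: none
Why: Barton–McCombie deoxygenation: the stannyl radical adds to C=S, the secondary C3 radical is released and reduced by the stannane, so the directing oxygen is removed while the C4 stereocentre is untouched.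

Step 6
Reactants: 8 4α-(tert-butyldimethylsilyloxymethyl)sclareolide
Product: 9 lactol of 8 (hemiacetal at the former lactone carbonyl, anomer mixture)
Conditions: DIBAL-H (1.2 equiv), CH2Cl2, −78 °C; Rochelle salt
Reagents that add atoms: none
Why: Partial reduction of the γ-lactone stops at the aluminium hemiacetal at −78 °C, as it does for sclareolide itself.

Step 7
Reactants: 9 lactol of 8
Product: 10 8α-hydroxy-9β-propargyl drimane with 4α-CH2OTBS
Conditions: dimethyl (1-diazo-2-oxopropyl)phosphonate, K2CO3, MeOH, rt → 40 °C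
Reagents that add atoms: dimethyl (1-diazo-2-oxopropyl)phosphonate, COP(=O)(OC)C(=[N+]=[N-])C(C)=O
Why: Ohira–Bestmann homologation acts on the open hydroxy-aldehyde tautomer of the lactol and turns the former lactone carbon into the internal alkyne carbon (C1') with one new carbon (C6'); C9 is β to the aldehyde and cannot epimerise.

Step 8
Reactants: 10 8α-hydroxy-9β-propargyl drimane with 4α-CH2OTBS
Product: 12 9β-propargyl drim-7-ene with free 4α-CH2OH, via desilylated diol alkyne 11 (not isolated)
Conditions: conc. H2SO4 (5 vol%), EtOH, 20 °C; NaHCO3 quench at full conversion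
Reagents that add atoms: none
Why: Acid-mediated E1 dehydration of a 9-substituted drimane 8α-ol should lose the ring proton at C7 to give the trisubstituted 7-ene, with any exocyclic isomer re-protonated and funnelled the same way if the reaction is stopped before drift to the 8(9)-ene; the medium also strips the silyl ether, which is restored in step 9.

Step 9
Reactants: 12 9β-propargyl drim-7-ene with free 4α-CH2OH
Product: 13 9β-propargyl drim-7-ene with 4α-CH2OTBS
Conditions: TBSCl, imidazole, DMF, rt
Reagents that add atoms: tert-butyldimethylsilyl chloride, CC(C)(C)[Si](C)(C)Cl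
Why: Silylation of the single hydroxyl keeps the alcohol away from the carbene complex and the vinylketene of the next step.

Step 10
Reactants: 14 2-bromopropene; 15 chromium hexacarbonyl
Product: 18 pentacarbonyl[methoxy(isopropenyl)carbene]chromium, via isopropenyllithium 16 (not isolated), via lithium acyl chromate 17 (not isolated)
Conditions: t-BuLi (2 equiv), Et2O, −78 °C; Cr(CO)6, Et2O, −78 °C → rt; then Me3OBF4, CH2Cl2/H2O, 0 °C
Reagents that add atoms: trimethyloxonium tetrafluoroborate, C[O+](C)C.F[B-](F)(F)F
Why: This is the standard Fischer carbene synthesis: the alkenyllithium adds to a CO ligand and the acyl metalate is O-methylated.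

Step 11
Reactants: 13 9β-propargyl drim-7-ene with 4α-CH2OTBS; 18 pentacarbonyl[methoxy(isopropenyl)carbene]chromium
Product: 20 2-(drimenylmethyl)-4-methoxy-5-methylphenol (C2' OH, C5' OMe, 4α-CH2OTBS), via arene tricarbonylchromium complex 19 (not isolated)
Conditions: 18 (1.5 equiv), THF (0.1 M), 50 °C, Ar; then air, EtOAc, rt
Reagents that add atoms: none
Why: Thermal loss of one CO from 18 lets the alkyne bind; insertion into Cr=C joins the carbene carbon (C5') to the unsubstituted alkyne carbon (C6'), CO insertion at the new carbene carbon gives a vinylketene (C1'–C2'), and 6π-electrocyclisation onto the isopropenyl CH2 (C2'–C3') followed by enolisation gives the Cr(CO)3-bound phenol 19, from which air releases 20. This is the Dötz benzannulation of an alkenyl(alkoxy)carbene complex with a terminal alkyne, a well-established pairing. The one carbocycle is assembled in a [3+2+1] sense and is closed by the electrocyclisation of the dienylketene. No stereocentre is formed, and those of the decalin lie away from the reacting alkyne. The selectivity needed is regiochemical: the substituted alkyne carbon must end next to the CO-derived carbon so that C2' is the free phenol and C5' the methyl ether, and the steric difference between H and the C11 methylene of a terminal alkyne secures this; the hindered C7–C8 alkene and the silyl ether should not engage the metal.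

Step 12
Reactants: 20 2-(drimenylmethyl)-4-methoxy-5-methylphenol
Product: 21 2-(drimenylmethyl)-4,4-dimethoxy-5-methylcyclohexa-2,5-dienone (C5' ketal, C2' ketone)
Conditions: PhI(OAc)2 (1.1 equiv), MeOH, 0 °C
Reagents that add atoms: methanol, CO
Why: Iodine(III) oxidation of a 4-methoxyphenol gives a phenoxenium-type intermediate that methanol traps at the methoxy-bearing para carbon, so the oxygen differentiation made in step 11 places the ketal at C5' and the ketone at C2'.

Step 13
Reactants: 21 quinone monoketal
Product: 22 C1'–C6' epoxide of 21 (epoxy enone, configuration as in the target)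
Conditions: t-BuOOH, aq. NaOH, N-benzylcinchoninium or N-benzylcinchonidinium chloride (10–20 mol%), toluene, 0 °C
Reagents that add atoms: tert-butyl hydroperoxide, CC(C)(C)OO
Why: Weitz–Scheffer epoxidation under cinchona phase-transfer catalysis, a known reaction of quinone monoketals, should attack the enone arm whose β-carbon (C6') is unsubstituted and leave the β-methyl arm; C1' and C6' are set together by the chiral ion pair because the decalin is too remote to bias the faces, and the cinchoninium or the pseudo-enantiomeric cinchonidinium salt is chosen to deliver the required diastereomer.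

Step 14
Reactants: 22 epoxy enone
Product: 23 C2' alcohol of 22 (OH trans to the epoxide oxygen, cis to the C11 methylene)
Conditions: NaBH4, CeCl3·7H2O, MeOH, −78 °C
Reagents that add atoms: none
Why: Luche reduction is 1,2-selective and, as for cyclic α,β-epoxy ketones in general, should deliver hydride from the epoxide-oxygen face, here also the face opposite the C11 methylene on the quaternary C1', so C2' is set trans to the oxirane.

Step 15
Reactants: 23 epoxy alcohol ketal
Product: 24 Epoxypholamin B
Conditions: 48% aq. HF, MeCN, 0 °C → rt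
Reagents that add atoms: water, O
Why: Aqueous HF hydrolyses the allylic dimethyl ketal to the C5' enone and cleaves the primary silyl ether in one operation, conditions that epoxyquinols tolerate, and no stereocentre is touched.

**Compound list**

1 | (+)-sclareolide | O=C1C[C@H]3[C@](C)(O1)CC[C@H]4C(C)(C)CCC[C@]34C | starting material
2 | 3β-hydroxysclareolide (OH equatorial) | O=C1C[C@H]3[C@](C)(O1)CC[C@H]4C(C)(C)[C@@H](O)CC[C@]34C | intermediate
3 | 3β-O-diethylhydrosilyl ether of 2 | O=C1C[C@H]3[C@](C)(O1)CC[C@H]4C(C)(C)[C@@H](O[SiH](CC)CC)CC[C@]34C | intermediate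
4 | oxasilolane (SiEt2 bridging O3 and the 4α-CH2) | O=C1C[C@H]3[C@](C)(O1)CC[C@H]4[C@]5(C)C[Si](CC)(CC)O[C@H]5CC[C@]34C | intermediate
5 | 3β-hydroxy-4α-(hydroxymethyl)sclareolide (4β-methyl) | O=C1C[C@H]3[C@](C)(O1)CC[C@H]4[C@](C)(CO)[C@@H](O)CC[C@]34C | intermediate
6 | 4α-(TBSO-methyl)-3β-hydroxysclareolide | O=C1C[C@H]3[C@](C)(O1)CC[C@H]4[C@](C)(CO[Si](C)(C)C(C)(C)C)[C@@H](O)CC[C@]34C | intermediate
7 | 3β-O-(imidazol-1-ylthiocarbonyl) derivative of 6 | O=C1C[C@H]3[C@](C)(O1)CC[C@H]4[C@](C)(CO[Si](C)(C)C(C)(C)C)[C@@H](OC(=S)n5ccnc5)CC[C@]34C | intermediate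
8 | 4α-(TBSO-methyl)sclareolide | O=C1C[C@H]3[C@](C)(O1)CC[C@H]4[C@](C)(CO[Si](C)(C)C(C)(C)C)CCC[C@]34C | intermediate
9 | lactol of 8 (anomer mixture) | OC1C[C@H]3[C@](C)(O1)CC[C@H]4[C@](C)(CO[Si](C)(C)C(C)(C)C)CCC[C@]34C | intermediate
10 | 8α-hydroxy-9β-propargyl drimane, 4α-CH2OTBS | C#CC[C@H]3[C@](C)(O)CC[C@H]4[C@](C)(CO[Si](C)(C)C(C)(C)C)CCC[C@]34C | intermediate
11 | 8α-hydroxy-9β-propargyl drimane, free 4α-CH2OH | C#CC[C@H]3[C@](C)(O)CC[C@H]4[C@](C)(CO)CCC[C@]34C | intermediate
12 | 9β-propargyl drim-7-ene, free 4α-CH2OH | C#CC[C@H]3C(C)=CC[C@H]4[C@](C)(CO)CCC[C@]34C | intermediate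
13 | 9β-propargyl drim-7-ene, 4α-CH2OTBS | C#CC[C@H]3C(C)=CC[C@H]4[C@](C)(CO[Si](C)(C)C(C)(C)C)CCC[C@]34C | intermediate
14 | 2-bromopropene | CC(Br)=C | starting material
15 | chromium hexacarbonyl | O=C=[Cr](=C=O)(=C=O)(=C=O)(=C=O)=C=O | starting material
16 | isopropenyllithium | [Li]C(C)=C | intermediate
17 | lithium pentacarbonyl(methacryloyl)chromate (acyl chromate) | [Li+].[O-]C(C(C)=C)=[Cr](=C=O)(=C=O)(=C=O)(=C=O)=C=O | intermediate
18 | pentacarbonyl[methoxy(isopropenyl)carbene]chromium | COC(C(C)=C)=[Cr](=C=O)(=C=O)(=C=O)(=C=O)=C=O | intermediate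
19 | tricarbonyl(η6-arene)chromium complex of 20 (written as arene plus Cr(CO)3 fragment) | COc1cc(C[C@H]3C(C)=CC[C@H]4[C@](C)(CO[Si](C)(C)C(C)(C)C)CCC[C@]34C)c(O)cc1C.O=C=[Cr](=C=O)=C=O | intermediate
20 | 2-(drimenylmethyl)-4-methoxy-5-methylphenol (C2' OH, C5' OMe) | COc1cc(C[C@H]3C(C)=CC[C@H]4[C@](C)(CO[Si](C)(C)C(C)(C)C)CCC[C@]34C)c(O)cc1C | intermediate
21 | 2-(drimenylmethyl)-4,4-dimethoxy-5-methylcyclohexa-2,5-dienone | CC1=CC(=O)C(C[C@H]3C(C)=CC[C@H]4[C@](C)(CO[Si](C)(C)C(C)(C)C)CCC[C@]34C)=CC1(OC)OC | intermediate
22 | C1'–C6' epoxide of 21 | CC1=CC(=O)[C@]2(C[C@H]3C(C)=CC[C@H]4[C@](C)(CO[Si](C)(C)C(C)(C)C)CCC[C@]34C)O[C@@H]2C1(OC)OC | intermediate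
23 | C2' alcohol of 22 (OH trans to epoxide O) | CC1=C[C@@H](O)[C@]2(C[C@H]3C(C)=CC[C@H]4[C@](C)(CO[Si](C)(C)C(C)(C)C)CCC[C@]34C)O[C@@H]2C1(OC)OC | intermediate
24 | Epoxypholamin B | CC1=C[C@@H](O)[C@]2(C[C@H]3C(C)=CC[C@H]4[C@](C)(CO)CCC[C@]34C)O[C@@H]2C1=O | target

**Step count and risks**

Total step count: 15. Longest linear sequence: 14 steps (1–9 and 11–15) from (+)-sclareolide; step 10 is a one-step branch.

Steps most likely to fail:

1. Step 13. The chiral ion pair may fail to distinguish the two faces of the C1'–C6' enone, and peroxide addition at the β-carbon next to the ketal may be slow. Fallback with auxiliary control, from 21 to 24: transketalisation of 21 with chiral threo-hydrobenzoin (PPTS, benzene, 60 °C, methanol removed) should give the C2-symmetric spiro-dioxolane dienone F1. Weitz–Scheffer epoxidation (t-BuOOH, DBU, THF, 0 °C), in which one phenyl group of the ketal screens a face of the C1'–C6' enone, should give the epoxy ketone F2; the enantiomer of the diol is chosen to match the required face. Luche reduction then gives the trans epoxy alcohol F3, and aqueous TFA followed by aq. HF–MeCN removes the ketal and the silyl ether to rejoin the route at 24.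

2. Step 8. Proton loss from the C8 cation may not be regioselective: the exocyclic alkene may persist, or the 7-ene may isomerise on to the tetrasubstituted 8(9)-ene. Fallback that fixes the alkene position by transposition, from 10 to 13: dehydration under E2 conditions (SOCl2, pyridine, CH2Cl2, −78 °C), where the equatorial leaving group can align only with the methyl hydrogens, should give the exocyclic C8-methylene alkene F4 with the silyl ether intact. Allylic oxidation (SeO2 cat., t-BuOOH, CH2Cl2) at the ring methylene gives the 7-hydroxy exocyclic alkene F5. Mitsunobu reaction with 2-nitrobenzenesulfonylhydrazide (PPh3, DEAD, −30 °C → rt) gives the N-allyl sulfonylhydrazine F6, which is not isolated. It loses sulfinic acid, and the allylic diazene transfers hydrogen to the exocyclic carbon by a retro-ene step with loss of N2, moving the alkene to C7–C8 and returning at 13.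

3. Step 11. Alkyne insertion next to the bulky C9 may be slow, the vinylcarbene or vinylketene intermediates may leak into non-aromatic products, and the electron-rich phenol may be over-oxidised during demetalation. Fallback by cross-coupling after excision of the lactone carbon, from 9 to 20: hypoiodite fragmentation of lactol 9 (PhI(OAc)2, I2, hν) should give the 8α-formyloxy C11 iodide F7. Commercial 4-methoxy-3-methylphenol is converted to its MOM ether F8 (MOMCl, i-Pr2NEt), which is ortho-lithiated (n-BuLi, TMEDA) and transmetalated (ZnCl2) to the arylzinc chloride F9. Palladium-catalysed Negishi coupling of F9 with F7 (Pd2(dba)3, PCyp3, NMI, THF/NMP) gives the C11-aryl formate F10. H2SO4/EtOH, as in step 8, removes the formate, MOM and silyl groups and dehydrates C8 to the 7-ene phenol–alcohol F11. Double silylation (TBSCl, imidazole) gives the bis-silyl ether F12, and K2CO3/MeOH cleaves the aryl silyl ether to return at 20.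

Further compounds
F1 | step 13 | threo-hydrobenzoin spiro-dioxolane analogue of dienone 21 (structures F1–F3 do not show the hand of the diol) | CC1=CC(=O)C(C[C@H]3C(C)=CC[C@H]4[C@](C)(CO[Si](C)(C)C(C)(C)C)CCC[C@]34C)=CC12OC(c5ccccc5)C(c5ccccc5)O2
F2 | step 13 | C1'–C6' epoxide of F1 | CC1=CC(=O)[C@]2(C[C@H]3C(C)=CC[C@H]4[C@](C)(CO[Si](C)(C)C(C)(C)C)CCC[C@]34C)O[C@@H]2C15OC(c6ccccc6)C(c6ccccc6)O5
F3 | step 13 | C2' alcohol of F2 (OH trans to epoxide O) | CC1=C[C@@H](O)[C@]2(C[C@H]3C(C)=CC[C@H]4[C@](C)(CO[Si](C)(C)C(C)(C)C)CCC[C@]34C)O[C@@H]2C15OC(c6ccccc6)C(c6ccccc6)O5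
F4 | step 8 | 9β-propargyl drimane with exocyclic C8 methylene, 4α-CH2OTBS | C#CC[C@H]3C(=C)CC[C@H]4[C@](C)(CO[Si](C)(C)C(C)(C)C)CCC[C@]34C
F5 | step 8 | 7-hydroxy derivative of F4 (C7 configuration immaterial) | C#CC[C@H]3C(=C)C(O)C[C@H]4[C@](C)(CO[Si](C)(C)C(C)(C)C)CCC[C@]34C
F6 | step 8 | C7 N-(2-nitrobenzenesulfonyl)hydrazine from F5 (not isolated) | C#CC[C@H]3C(=C)C(N(N)S(=O)(=O)c5ccccc5[N+](=O)[O-])C[C@H]4[C@](C)(CO[Si](C)(C)C(C)(C)C)CCC[C@]34C
F7 | step 11 | 8α-formyloxy-11-iodo drimane, 4α-CH2OTBS | IC[C@H]3[C@](C)(OC=O)CC[C@H]4[C@](C)(CO[Si](C)(C)C(C)(C)C)CCC[C@]34C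
F8 | step 11 | 1-methoxy-4-(methoxymethoxy)-2-methylbenzene | COCOc1ccc(OC)c(C)c1
F9 | step 11 | [5-methoxy-2-(methoxymethoxy)-4-methylphenyl]zinc chloride (not isolated) | COCOc1cc(C)c(OC)cc1[Zn]Cl
F10 | step 11 | C11-aryl 8α-formate (aryl MOM ether, 4α-CH2OTBS) | COCOc1cc(C)c(OC)cc1C[C@H]3[C@](C)(OC=O)CC[C@H]4[C@](C)(CO[Si](C)(C)C(C)(C)C)CCC[C@]34C
F11 | step 11 | 2-(drimenylmethyl)-4-methoxy-5-methylphenol with free 4α-CH2OH | COc1cc(C[C@H]3C(C)=CC[C@H]4[C@](C)(CO)CCC[C@]34C)c(O)cc1C
F12 | step 11 | bis-TBS ether of F11 (aryl and primary silyl ethers) | COc1cc(C[C@H]3C(C)=CC[C@H]4[C@](C)(CO[Si](C)(C)C(C)(C)C)CCC[C@]34C)c(O[Si](C)(C)C(C)(C)C)cc1C
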